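## The problem

Gnetucleistol F (26) is a trans-2-aryl-3-(hydroxymethyl)-2,3-dihydrobenzofuran. Its benzo ring (ring A) carries a methoxy group at C7 and, at C5, an (E)-ethene bridge to a resorcinol (ring C); C2 carries the 4-hydroxy-3,5-dimethoxyphenyl ring B and C3 carries CH2OH. The skeleton is easy to assemble from three arenes; the difficulty is the two adjacent stereocentres, C2 (R) and C3 (S), as one enantiomer. The two centres are unequal. C2 is a benzylic aryl ether para to an oxygen donor, so it can open (cation in acid, quinone methide from the free phenoxide in base) and re-close to the more stable trans isomer. C3 can therefore correct C2, but nothing in the molecule can set C3, which must come from a catalyst, with C2 following it. Three phenols and an electron-rich stilbene exclude oxidants and strong acid late, so any oxidative trimming of the C3 side chain must come before the stilbene, and the last step must be mild. The feature that opens the chosen route is that C2 and C3 are the two furan carbons of a 7-methoxybenzofuran: O1–C2=C3 is an enol ether whose C2–H is the most acidic proton. Once C2 is bonded to a tetracoordinate boron, C3 is a nucleophile and C2 can receive ring B from boron on the opposite face of the flat ring.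

## Retrosynthesis

**Stilbene and phenols last (26 ⇒ 25 ⇒ 19 + 24).** Four O–Si bonds and the stilbene C=C are cut, the latter by a Horner–Wadsworth–Emmons olefination. The stilbene cannot survive the oxidative cleavage needed at C3, so it has to be formed afterwards. Cutting at the alkene rather than at an aryl–vinyl bond lets the C5 carbon travel from the start as a masked aldehyde, inert to organolithium and palladium reagents. Silyl ethers are chosen because buffered fluoride is the one deprotection the finished molecule tolerates. This removes ring C and leaves aldehyde 19 and phosphonate 24, which comes from 3,5-dihydroxybenzaldehyde 20 through 21, 22 and 23. The forward step must be E-selective and must not disturb aryl silyl ethers.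

**Protecting-group exchange (19 ⇒ 18 ⇒ 17).** Two O–Si bonds are cut, and behind them a methoxymethyl (MOM) ether and a dioxolane. The groups that serve the first half (MOM is fluoride-proof, the dioxolane is proof against n-BuLi and hydride) are not those that serve the endgame. Both leave in one acid step from 17, at a stage with no stilbene to trap a C2 cation, and one silylation of 18 covers the phenol and the primary alcohol together.

**The one-carbon side chain (17 ⇒ 15 ⇒ 14).** The CH2OH carbon is traced back through aldehyde 16 and the propenyl compound 15 to the allyl compound 14. The CH2 bonded to C3 is kept and two carbons are cut off. An allyl group is accepted because it is the best carbon electrophile for catalyst-controlled attack at C3, whereas a formaldehyde equivalent would offer no handle for a chiral catalyst. The forward steps must stop the isomerisation at the propenyl stage and reduce 16 before it can enolise.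

**Hydrogen for boron (14 ⇒ 13).** The C2–H bond is replaced by C2–B. This costs one step but is what allows ring B to be delivered to C2 stereospecifically. The forward reaction must proceed with retention.

**Key disconnection (13 ⇒ 6 + 9 + 10, through 11 and 12).** The bonds C3–CH2 and C2–aryl are cut together. Against building the furan ring by cyclisation, this cut buys the ring ready-made and creates both stereocentres in one bond-forming event from three flat, stable fragments, with trans fixed by mechanism. The precursors are benzofuran 6 (lithiated to 11), arylboronate 9 (giving borate 12) and allyl acetate 10. The forward reaction must attack C3 rather than transmetallate, migrate ring B anti to the incoming allyl group, and discriminate the two faces of C3.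

**Building blocks (6 ⇒ 5 ⇒ 4 ⇒ 1 + 2; 9 ⇒ 8 ⇒ 7).** The furan ring of 6 is cut at C7a–O and C3a–C3, back to 5-iodovanillin 1 and trimethylsilylacetylene 2 through alkynylphenol 3. Boronate 9 is cut at C–B back to bromide 8 and 4-bromo-2,6-dimethoxyphenol 7. A MOM ether is used on ring B because a silyl ether would be lost to fluoride in the protodeboronation, leaving a phenoxide para to the C2–B carbon.

## Roads not taken

**Alternative 1:** ring contraction of a flavanone. The cut is C3–C3a, leading back to flavanone A1. Forward, PhI(OAc)2 (trivalent iodine) with H2SO4 in trimethyl orthoformate would iodinate C3 of the enol ether of A1 and drive a 1,2-shift of ring A from C4 to C3, giving the trans ester A2 with the old C4 as CO2Me.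
- Merits: the reaction type is known; C3 arrives at the carboxylate level, so one reduction gives CH2OH; trans is inherent; the bromide allows a one-step Heck stilbene formation. After the key step this road is about three steps shorter than the chosen one, and better precedented.
- Weak points: the rearrangement is a contest of migratory aptitudes between ring A (contraction) and ring B (shift from C2 to C3). Here ring B is trioxygenated and ring A carries bromine, the wrong way round, which is why ring B must be detuned as a pivalate. The absolute configuration is not created in the key step: A1 must be made enantioenriched beforehand and then survive strong acid, in which such pyranones open and re-close reversibly.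
- Comparison: the chosen plan sets against the shorter endgame that both stereocentres are made under catalyst control in the bond-forming step, under near-neutral conditions, with no competing migration.

**Alternative 2:** [4+1] annulation of a quinone methide with a chiral sulfonium benzylide. The cuts are C2–C3 and O1–C2. Forward, base would release quinone methide A4 from sulfone A3 and the ylide from sulfonium salt A5 (or its antipode). The ylide carbon adds to the exocyclic carbon of A4 and the phenoxide displaces the sulfide, giving A6.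
- Merits: the ring and both stereocentres form in one step, and C3 already carries CH2O, so no side-chain degradation is needed. If it worked, it would be the shortest road.
- Weak points: A4 has an alkyl-type substituent with hydrogens and a silyloxy group next to the methide carbon, and can tautomerise or eliminate instead of accepting a nucleophile. The ylide from A5 is only semi-stabilised and electron-rich, so it is hard to generate with the mild base that A4 tolerates. The chiral sulfide is stoichiometric, and enantiocontrol rests on a stepwise addition and closure that may be reversible.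
- Comparison: the chosen plan is longer but starts from a stable aromatic benzofuran, uses a catalytic source of chirality, and fixes trans by a stereospecific migration.

**Alternative 3:** three-component conjunctive coupling on an open chain. The cuts are C3–C3a and C2–aryl. Forward, alkenyl boronate A7 and aryllithium A8 form a borate that meets aryl triflate A9 on zerovalent palladium generated from Pd(OAc)2 and a Mandyphos diphosphine. Palladium bonds C3 as ring B shifts from boron to C2, giving A10; oxidation of C–B and displacement of fluoride would then close the furan ring.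
- Merits: the reaction class is established, so its key step needs no new method, a clear advantage over the chosen plan. C3 also arrives with CH2O in place.
- Weak points: substituted alkenyl boronates such as A7 are the difficult substrates of this chemistry; the organopalladium intermediate has an oxygen in the β-position; A9 is flanked by fluorine and must couple at a congested carbon. The ring is not formed in the key step, so oxidation, ring closure and adjustment of the ester follow, and diastereocontrol must be won on an open chain.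
- Comparison: step counts after the key step are similar. The chosen plan offers diastereocontrol locked in a ring that already exists and simpler fragments; its price is the unproven key step.

Key step: step 6

Assumption: the enantiomer of H8-BINAP that delivers the drawn configuration at C3 is fixed in a first screen on the benzofuran-2-yl borate, and the route is written for it.

## Route

Step 1
Reactants: 1 5-iodovanillin; 2 trimethylsilylacetylene
Product: 4 7-methoxy-2-(trimethylsilyl)-1-benzofuran-5-carbaldehyde, via alkynylphenol 3 (not isolated)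
Conditions: Pd(PPh3)2Cl2 (3 mol %), CuI (5 mol %), Et3N, DMF, 70 °C
Reagents that add atoms: none
Why: Sonogashira coupling of the aryl iodide, followed in the same flask by metal-promoted 5-endo-dig addition of the phenol (acidified by the para formyl group) to the alkyne of 3; the silyl group keeps the alkyne monofunctional.

Step 2
Reactants: 4 7-methoxy-2-(trimethylsilyl)-1-benzofuran-5-carbaldehyde
Product: 5 7-methoxy-1-benzofuran-5-carbaldehyde
Conditions: TBAF (1.1 equiv), THF (wet), 0 °C → rt
Reagents that add atoms: none
Why: Fluoride-induced protodesilylation of the heteroaryl C–Si bond at the furan α-position; aldehyde and methyl ether are inert.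

Step 3
Reactants: 5 7-methoxy-1-benzofuran-5-carbaldehyde
Product: 6 2-(7-methoxy-1-benzofuran-5-yl)-1,3-dioxolane
Conditions: ethylene glycol, p-TsOH·H2O (5 mol %), toluene, reflux, Dean–Stark
Reagents that add atoms: ethylene glycol, OCCO
Why: Acid-catalysed acetalisation with azeotropic removal of water; the dioxolane protects the aldehyde from n-BuLi in step 6 and from NaBH4 in step 9.

Step 4
Reactants: 7 4-bromo-2,6-dimethoxyphenol
Product: 8 5-bromo-1,3-dimethoxy-2-(methoxymethoxy)benzene
Conditions: NaH (1.2 equiv), MOMCl (1.3 equiv), DMF, 0 °C → rt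
Reagents that add atoms: chloromethyl methyl ether (MOMCl), COCCl
Why: Williamson-type O-alkylation of the sodium phenoxide; the MOM ether withstands the fluoride of step 7 and leaves together with the dioxolane in step 10.

Step 5
Reactants: 8 5-bromo-1,3-dimethoxy-2-(methoxymethoxy)benzene
Product: 9 2-[3,5-dimethoxy-4-(methoxymethoxy)phenyl]-4,4,5,5-tetramethyl-1,3,2-dioxaborolane
Conditions: B2pin2 (1.2 equiv), Pd(dppf)Cl2 (3 mol %), KOAc (3 equiv), 1,4-dioxane, 90 °C
Reagents that add atoms: bis(pinacolato)diboron, CC1(C)OB(B2OC(C)(C)C(C)(C)O2)OC1(C)C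
Why: Miyaura borylation of an aryl bromide; the weak base KOAc prevents onward Suzuki coupling of the product.

Step 6
Reactants: 6 2-(7-methoxy-1-benzofuran-5-yl)-1,3-dioxolane; 9 2-[3,5-dimethoxy-4-(methoxymethoxy)phenyl]-4,4,5,5-tetramethyl-1,3,2-dioxaborolane; 10 allyl acetate
Product: 13 2-[(2R,3R)-5-(1,3-dioxolan-2-yl)-2-[3,5-dimethoxy-4-(methoxymethoxy)phenyl]-7-methoxy-3-(prop-2-en-1-yl)-2,3-dihydro-1-benzofuran-2-yl]-4,4,5,5-tetramethyl-1,3,2-dioxaborolane (allyl trans to ring B; boron cis to allyl), via 2-lithiobenzofuran 11 (not isolated), via lithium borate 12 (not isolated)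
Conditions: n-BuLi (1.0 equiv), THF, −78 °C, 1 h; 9, −78 → 0 °C; then Pd2(dba)3 (2.5 mol %), H8-BINAP (6 mol %; the enantiomer that gives (2R,3R)-13), 10 (1.5 equiv), THF, 0 °C → rt
Reagents that add atoms: none
Why: Proposed new method: n-BuLi removes the acidic C2–H of 6 to give 11, which adds to the boron of 9 to give borate 12, whose furan C2=C3 bond is an electron-rich alkenyl borate; zerovalent palladium from Pd2(dba)3 and the diphosphine ionises 10 to a cationic allyl complex of divalent palladium, and C3 of 12 attacks an allyl terminus from outside the metal while ring B shifts from boron to C2 antiperiplanar to the forming C3–CH2 bond, so two skeletal bonds and two stereocentres arise in one 1,2-metallate event. The closest known reaction type is the enantioselective palladium-allyl-induced 1,2-boronate migration of indol-2-yl borates to 2,3-disubstituted indolin-2-yl boronic esters; benzofuran-2-yl borates have not been shown in it and their C3 is the weaker nucleophile. No ring is closed: the furan ring is kept and only dearomatised. The C3 configuration is controlled by the chiral diphosphine on palladium, which selects the face of C3 that meets the allyl ligand. The C2 configuration is controlled by C3 through the stereospecific anti migration, which places ring B trans to the allyl group and boron cis to it. The step needs attack at C3 rather than transmetallation of the borate to palladium (which would give plain allyl–aryl coupling); the tetracoordinate pinacol borate without added base or water is a poor transmetallating partner, and the ring oxygen raises the electron density at C3. Migration of the aryl group rather than a pinacol oxygen is inherent to carbon ligands on boron, and the MOM ether, the dioxolane and the 7-methoxy group are inert spectators.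

Step 7
Reactants: 13 the boronic ester from step 6
Product: 14 2-[(2R,3R)-2-[3,5-dimethoxy-4-(methoxymethoxy)phenyl]-7-methoxy-3-(prop-2-en-1-yl)-2,3-dihydro-1-benzofuran-5-yl]-1,3-dioxolane (trans)
Conditions: TBAF·3H2O (2 equiv), toluene, 45 °C
Reagents that add atoms: none
Why: Fluoride-promoted protodeboronation of a tertiary benzylic boronic ester, a reaction type that goes with retention because the fluoroborate is protonated by water at the C–B bond from the front (SE2); hydrogen takes the place of boron, cis to the allyl group, so ring B and allyl stay trans. MOM ether, acetal and alkene do not react with fluoride.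

Step 8
Reactants: 14 the allyl compound from step 7
Product: 15 2-[(2R,3R)-2-[3,5-dimethoxy-4-(methoxymethoxy)phenyl]-7-methoxy-3-[(E)-prop-1-en-1-yl]-2,3-dihydro-1-benzofuran-5-yl]-1,3-dioxolane
Conditions: RuHCl(CO)(PPh3)3 (5 mol %), toluene, 80 °C
Reagents that add atoms: none
Why: Ruthenium hydride-catalysed alkene isomerisation (insertion, β-hydride elimination) moves the terminal double bond one position to the more stable disubstituted alkene; a further shift would need a tertiary ruthenium alkyl at C3 and is much slower, so C3 is untouched. Either alkene geometry serves the next step.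

Step 9
Reactants: 15 the propenyl compound from step 8
Product: 17 [(2R,3S)-5-(1,3-dioxolan-2-yl)-2-[3,5-dimethoxy-4-(methoxymethoxy)phenyl]-7-methoxy-2,3-dihydro-1-benzofuran-3-yl]methanol, via 3-carbaldehyde 16 (not isolated)
Conditions: O3, CH2Cl2/MeOH 3:1, −78 °C (Sudan Red 7B end point); then NaBH4 (5 equiv), −78 → 0 °C
Reagents that add atoms: ozone, [O-][O+]=O
Why: Ozonolysis of the only alkene with reductive work-up in the same flask; aldehyde 16 is reduced cold before it can enolise at C3 or lose the ring oxygen by β-elimination, and the dye marks the end point before ozone attacks the arenes. The change of descriptor at C3 is formal.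

Step 10
Reactants: 17 the alcohol from step 9
Product: 18 (2R,3S)-2-(4-hydroxy-3,5-dimethoxyphenyl)-3-(hydroxymethyl)-7-methoxy-2,3-dihydro-1-benzofuran-5-carbaldehyde
Conditions: 6 M HCl (aq)/THF 1:4, 40 °C
Reagents that add atoms: water, O
Why: Acid hydrolysis removes the dioxolane and the aryl MOM ether in one operation; should the C2–O bond ionise, re-closure anti to the C3 substituent returns the trans isomer, and no stilbene is present to trap a cation.

Step 11
Reactants: 18 the phenol aldehyde from step 10
Product: 19 (2R,3S)-3-({[tert-butyl(dimethyl)silyl]oxy}methyl)-2-(4-{[tert-butyl(dimethyl)silyl]oxy}-3,5-dimethoxyphenyl)-7-methoxy-2,3-dihydro-1-benzofuran-5-carbaldehyde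
Conditions: TBSCl (3 equiv), imidazole (6 equiv), DMF, rt
Reagents that add atoms: tert-butyldimethylsilyl chloride (TBSCl), CC(C)(C)[Si](C)(C)Cl
Why: Imidazole-mediated silylation of the phenol and the primary alcohol; the phenol must be masked because a para phenoxide could expel the ring A oxygen from C2 under the basic conditions of step 16.

Step 12
Reactants: 20 3,5-dihydroxybenzaldehyde
Product: 21 3,5-bis(triisopropylsilyloxy)benzaldehyde
Conditions: TIPSCl (2.3 equiv), imidazole (5 equiv), DMF, rt
Reagents that add atoms: triisopropylsilyl chloride (TIPSCl), CC(C)[Si](Cl)(C(C)C)C(C)C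
Why: Silylation of both phenols; the bulky silyl ethers are chosen to withstand the base of step 16.

Step 13
Reactants: 21 3,5-bis(triisopropylsilyloxy)benzaldehyde
Product: 22 [3,5-bis(triisopropylsilyloxy)phenyl]methanol
Conditions: NaBH4, THF/MeOH, 0 °C
Reagents that add atoms: none
Why: Borohydride reduction of an aryl aldehyde; aryl silyl ethers are stable at 0 °C.

Step 14
Reactants: 22 [3,5-bis(triisopropylsilyloxy)phenyl]methanol
Product: 23 [5-(bromomethyl)-1,3-phenylene]bis(oxy)bis(triisopropylsilane)
Conditions: CBr4 (1.3 equiv), PPh3 (1.3 equiv), CH2Cl2, 0 °C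
Reagents that add atoms: tetrabromomethane, BrC(Br)(Br)Br
Why: Appel bromination of a benzylic alcohol under neutral conditions.

Step 15
Reactants: 23 the benzyl bromide from step 14
Product: 24 diethyl {[3,5-bis(triisopropylsilyloxy)phenyl]methyl}phosphonate
Conditions: P(OEt)3 (neat, 5 equiv), 130 °C
Reagents that add atoms: triethyl phosphite, CCOP(OCC)OCC
Why: Arbuzov reaction of a benzylic bromide; bromoethane distils off.

Step 16
Reactants: 19 the bis-silylated aldehyde from step 11; 24 the phosphonate from step 15
Product: 25 (2R,3S)-5-[(E)-2-[3,5-bis(triisopropylsilyloxy)phenyl]ethenyl]-3-({[tert-butyl(dimethyl)silyl]oxy}methyl)-2-(4-{[tert-butyl(dimethyl)silyl]oxy}-3,5-dimethoxyphenyl)-7-methoxy-2,3-dihydro-1-benzofuran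
Conditions: 24 (1.3 equiv), KOtBu (1.25 equiv), THF, 0 °C; then 19, 0 °C → rt
Reagents that add atoms: none
Why: Horner–Wadsworth–Emmons olefination of a benzylic phosphonate anion with an aryl aldehyde, E-selective through the more stable anti oxaphosphetane; no acidic OH is present and neither stereocentre bears an acidifying group.

Step 17
Reactants: 25 the tetrasilyl ether from step 16
Product: 26 gnetucleistol F, 5-[(E)-2-[(2R,3S)-2-(4-hydroxy-3,5-dimethoxyphenyl)-3-(hydroxymethyl)-7-methoxy-2,3-dihydro-1-benzofuran-5-yl]ethenyl]benzene-1,3-diol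
Conditions: TBAF (8 equiv), AcOH (8 equiv), THF, 0 °C → rt
Reagents that add atoms: none
Why: Fluoride cleaves the three aryl silyl ethers and the primary silyl ether; acetic acid keeps the phenols protonated, so no phenoxide is available to open the ring at C2.

## Compound list

1 | 5-iodovanillin (4-hydroxy-3-iodo-5-methoxybenzaldehyde) | COc1cc(C=O)cc(I)c1O | starting material
2 | trimethylsilylacetylene | C#C[Si](C)(C)C | starting material
3 | 4-hydroxy-3-methoxy-5-[(trimethylsilyl)ethynyl]benzaldehyde | COc1cc(C=O)cc(C#C[Si](C)(C)C)c1O | intermediate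
4 | 7-methoxy-2-(trimethylsilyl)-1-benzofuran-5-carbaldehyde | COc1cc(C=O)cc2cc([Si](C)(C)C)oc12 | intermediate
5 | 7-methoxy-1-benzofuran-5-carbaldehyde | COc1cc(C=O)cc2ccoc12 | intermediate
6 | 2-(7-methoxy-1-benzofuran-5-yl)-1,3-dioxolane | COc1cc(C2OCCO2)cc2ccoc12 | intermediate
7 | 4-bromo-2,6-dimethoxyphenol | COc1cc(Br)cc(OC)c1O | starting material
8 | 5-bromo-1,3-dimethoxy-2-(methoxymethoxy)benzene | COCOc1c(OC)cc(Br)cc1OC | intermediate
9 | 2-[3,5-dimethoxy-4-(methoxymethoxy)phenyl]-4,4,5,5-tetramethyl-1,3,2-dioxaborolane | COCOc1c(OC)cc(B2OC(C)(C)C(C)(C)O2)cc1OC | intermediate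
10 | allyl acetate | CC(=O)OCC=C | starting material
11 | [5-(1,3-dioxolan-2-yl)-7-methoxy-1-benzofuran-2-yl]lithium | COc1cc(C2OCCO2)cc2cc([Li])oc12 | intermediate
12 | lithium [5-(1,3-dioxolan-2-yl)-7-methoxy-1-benzofuran-2-yl][3,5-dimethoxy-4-(methoxymethoxy)phenyl](pinacolato)borate | [Li+].COCOc1c(OC)cc([B-]2(c3cc4cc(C5OCCO5)cc(OC)c4o3)OC(C)(C)C(C)(C)O2)cc1OC | intermediate
13 | 2-[(2R,3R)-5-(1,3-dioxolan-2-yl)-2-[3,5-dimethoxy-4-(methoxymethoxy)phenyl]-7-methoxy-3-(prop-2-en-1-yl)-2,3-dihydro-1-benzofuran-2-yl]-4,4,5,5-tetramethyl-1,3,2-dioxaborolane | COCOc1c(OC)cc([C@]2(B3OC(C)(C)C(C)(C)O3)Oc3c(OC)cc(C4OCCO4)cc3[C@H]2CC=C)cc1OC | intermediate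
14 | 2-[(2R,3R)-2-[3,5-dimethoxy-4-(methoxymethoxy)phenyl]-7-methoxy-3-(prop-2-en-1-yl)-2,3-dihydro-1-benzofuran-5-yl]-1,3-dioxolane | COCOc1c(OC)cc([C@@H]2Oc3c(OC)cc(C4OCCO4)cc3[C@H]2CC=C)cc1OC | intermediate
15 | 2-[(2R,3R)-2-[3,5-dimethoxy-4-(methoxymethoxy)phenyl]-7-methoxy-3-[(E)-prop-1-en-1-yl]-2,3-dihydro-1-benzofuran-5-yl]-1,3-dioxolane | COCOc1c(OC)cc([C@@H]2Oc3c(OC)cc(C4OCCO4)cc3[C@H]2/C=C/C)cc1OC | intermediate
16 | (2R,3R)-5-(1,3-dioxolan-2-yl)-2-[3,5-dimethoxy-4-(methoxymethoxy)phenyl]-7-methoxy-2,3-dihydro-1-benzofuran-3-carbaldehyde | COCOc1c(OC)cc([C@@H]2Oc3c(OC)cc(C4OCCO4)cc3[C@H]2C=O)cc1OC | intermediate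
17 | [(2R,3S)-5-(1,3-dioxolan-2-yl)-2-[3,5-dimethoxy-4-(methoxymethoxy)phenyl]-7-methoxy-2,3-dihydro-1-benzofuran-3-yl]methanol | COCOc1c(OC)cc([C@@H]2Oc3c(OC)cc(C4OCCO4)cc3[C@H]2CO)cc1OC | intermediate
18 | (2R,3S)-2-(4-hydroxy-3,5-dimethoxyphenyl)-3-(hydroxymethyl)-7-methoxy-2,3-dihydro-1-benzofuran-5-carbaldehyde | COc1cc([C@@H]2Oc3c(OC)cc(C=O)cc3[C@H]2CO)cc(OC)c1O | intermediate
19 | (2R,3S)-3-({[tert-butyl(dimethyl)silyl]oxy}methyl)-2-(4-{[tert-butyl(dimethyl)silyl]oxy}-3,5-dimethoxyphenyl)-7-methoxy-2,3-dihydro-1-benzofuran-5-carbaldehyde | COc1cc([C@@H]2Oc3c(OC)cc(C=O)cc3[C@H]2CO[Si](C)(C)C(C)(C)C)cc(OC)c1O[Si](C)(C)C(C)(C)C | intermediate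
20 | 3,5-dihydroxybenzaldehyde | O=Cc1cc(O)cc(O)c1 | starting material
21 | 3,5-bis(triisopropylsilyloxy)benzaldehyde | O=Cc1cc(O[Si](C(C)C)(C(C)C)C(C)C)cc(O[Si](C(C)C)(C(C)C)C(C)C)c1 | intermediate
22 | [3,5-bis(triisopropylsilyloxy)phenyl]methanol | OCc1cc(O[Si](C(C)C)(C(C)C)C(C)C)cc(O[Si](C(C)C)(C(C)C)C(C)C)c1 | intermediate
23 | [5-(bromomethyl)-1,3-phenylene]bis(oxy)bis(triisopropylsilane) | BrCc1cc(O[Si](C(C)C)(C(C)C)C(C)C)cc(O[Si](C(C)C)(C(C)C)C(C)C)c1 | intermediate
24 | diethyl {[3,5-bis(triisopropylsilyloxy)phenyl]methyl}phosphonate | CCOP(=O)(Cc1cc(O[Si](C(C)C)(C(C)C)C(C)C)cc(O[Si](C(C)C)(C(C)C)C(C)C)c1)OCC | intermediate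
25 | (2R,3S)-5-[(E)-2-[3,5-bis(triisopropylsilyloxy)phenyl]ethenyl]-3-({[tert-butyl(dimethyl)silyl]oxy}methyl)-2-(4-{[tert-butyl(dimethyl)silyl]oxy}-3,5-dimethoxyphenyl)-7-methoxy-2,3-dihydro-1-benzofuran | COc1cc([C@@H]2Oc3c(OC)cc(/C=C/c4cc(O[Si](C(C)C)(C(C)C)C(C)C)cc(O[Si](C(C)C)(C(C)C)C(C)C)c4)cc3[C@H]2CO[Si](C)(C)C(C)(C)C)cc(OC)c1O[Si](C)(C)C(C)(C)C | intermediate
26 | gnetucleistol F, 5-[(E)-2-[(2R,3S)-2-(4-hydroxy-3,5-dimethoxyphenyl)-3-(hydroxymethyl)-7-methoxy-2,3-dihydro-1-benzofuran-5-yl]ethenyl]benzene-1,3-diol | COc1cc([C@@H]2Oc3c(OC)cc(/C=C/c4cc(O)cc(O)c4)cc3[C@H]2CO)cc(OC)c1O | target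

## Step count and least certain steps

Total: 17 steps. Longest linear sequence: 11 steps from 1 (steps 1, 2, 3, 6, 7, 8, 9, 10, 11, 16, 17).

**Step 6 (key step, the one step beyond known chemistry).** The most likely failure is capture of the allyl palladium complex by transmetallation of the borate, giving allyl–aryl coupling without migration, because C3 of a benzofuran is a weaker nucleophile than C3 of an indole. The second risk is weak facial discrimination at C3.

The fallback uses known chemistry, sets out from 8 and 1, and returns at 17, which also bypasses steps 7 to 9: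
- Bromine–lithium exchange on 8 (n-BuLi, THF, −78 °C) gives [3,5-dimethoxy-4-(methoxymethoxy)phenyl]lithium F1, which is trapped with paraformaldehyde to give [3,5-dimethoxy-4-(methoxymethoxy)phenyl]methanol F2.
- Mitsunobu etherification of 1 with F2 (PPh3, DIAD, THF) gives 4-{[3,5-dimethoxy-4-(methoxymethoxy)phenyl]methoxy}-3-iodo-5-methoxybenzaldehyde F3.
- Silyl-transfer acetalisation (1,2-bis(trimethylsilyloxy)ethane, cat. TMSOTf, CH2Cl2, −78 °C, mild enough for the MOM and benzylic ethers) gives the dioxolane F4.
- Palladium-catalysed coupling of the aryl iodide with methyl diazoacetate (Pd(PPh3)4, Ag2CO3, Et3N, toluene, rt) gives the aryldiazoacetate F5.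
- Intramolecular C–H insertion of the dirhodium carbenoid (Rh2(DOSP)4 as the enantiomer that leads to the 2R series, hexane/toluene, −50 °C) into the benzylic ether C–H closes the furan ring to the cis ester F6, with C2 set by the catalyst.
- NaOMe in MeOH epimerises C3 to the trans ester F7, and LiAlH4 reduces it to 17.

**Step 7.** The most likely failure is loss of configurational integrity at C2: if a free benzylic carbanion forms, it is protonated on the face away from the allyl group, which gives the cis isomer. The C–B cleavage may also be sluggish because ring B is electron-rich.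

The fallback sets out from 13 and returns at 14, and makes C2 independent of the boron stereochemistry:
- Oxidation with NaBO3·4H2O (THF/H2O, 0 °C) gives (2R)-2-[5-(1,3-dioxolan-2-yl)-2-hydroxy-3-methoxyphenyl]-1-[3,5-dimethoxy-4-(methoxymethoxy)phenyl]pent-4-en-1-one F8, in equilibrium with its cyclic hemiketal.
- It is reduced at once with NaBH4 (MeOH, −20 °C), to limit enolisation next to the ketone, giving the carbinol (1RS,2R)-2-[5-(1,3-dioxolan-2-yl)-2-hydroxy-3-methoxyphenyl]-1-[3,5-dimethoxy-4-(methoxymethoxy)phenyl]pent-4-en-1-ol F9.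
- Acid-catalysed cyclodehydration (camphorsulfonic acid cat., CH2Cl2, 4 Å sieves, 0 °C) closes the ring through the benzylic cation anti to the allyl group and gives trans 14.

**Step 8.** The most likely failure is over-migration of the double bond into conjugation with ring A, which erases C3 and ends in aromatisation to the benzofuran.

The fallback sets out from 14 and returns at 17, and avoids metal hydrides:
- Ozonolysis with PPh3 work-up gives 2-[(2R,3R)-5-(1,3-dioxolan-2-yl)-2-[3,5-dimethoxy-4-(methoxymethoxy)phenyl]-7-methoxy-2,3-dihydro-1-benzofuran-3-yl]acetaldehyde F10.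
- TBSOTf and Et3N (CH2Cl2, 0 °C) give its silyl enol ether tert-butyl({2-[(2R,3R)-5-(1,3-dioxolan-2-yl)-2-[3,5-dimethoxy-4-(methoxymethoxy)phenyl]-7-methoxy-2,3-dihydro-1-benzofuran-3-yl]ethenyl}oxy)dimethylsilane F11; enolisation involves only the CH2 group, not C3.
- A second ozonolysis with NaBH4 work-up, as in step 9, gives 17.

**Step 10.** The most likely failure is acid-induced ionisation of the C2–O bond with solvolysis, before the aryl MOM ether is fully cleaved.

The fallback sets out from 17 and returns at 18, and separates the two deprotections into mild operations of different mechanism: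
- PPTS in acetone/H2O at 50 °C hydrolyses only the dioxolane and gives (2R,3S)-2-[3,5-dimethoxy-4-(methoxymethoxy)phenyl]-3-(hydroxymethyl)-7-methoxy-2,3-dihydro-1-benzofuran-5-carbaldehyde F12.
- TMSOTf with 2,2′-bipyridyl (CH2Cl2, 0 °C) converts the aryl MOM ether through a pyridinium intermediate into a trimethylsilyl ether under non-protic, buffered conditions; aqueous work-up hydrolyses it, and the transient silyl ether of the primary alcohol, to give 18.

## Further compounds

F1 | step 6 | [3,5-dimethoxy-4-(methoxymethoxy)phenyl]lithium | COCOc1c(OC)cc([Li])cc1OC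
F2 | step 6 | [3,5-dimethoxy-4-(methoxymethoxy)phenyl]methanol | COCOc1c(OC)cc(CO)cc1OC
F3 | step 6 | 4-{[3,5-dimethoxy-4-(methoxymethoxy)phenyl]methoxy}-3-iodo-5-methoxybenzaldehyde | COCOc1c(OC)cc(COc2c(I)cc(C=O)cc2OC)cc1OC
F4 | step 6 | 2-(4-{[3,5-dimethoxy-4-(methoxymethoxy)phenyl]methoxy}-3-iodo-5-methoxyphenyl)-1,3-dioxolane | COCOc1c(OC)cc(COc2c(I)cc(C3OCCO3)cc2OC)cc1OC
F5 | step 6 | methyl 2-diazo-2-[2-{[3,5-dimethoxy-4-(methoxymethoxy)phenyl]methoxy}-5-(1,3-dioxolan-2-yl)-3-methoxyphenyl]acetate | COCOc1c(OC)cc(COc2c(C(=[N+]=[N-])C(=O)OC)cc(C3OCCO3)cc2OC)cc1OC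
F6 | step 6 | methyl (2R,3S)-5-(1,3-dioxolan-2-yl)-2-[3,5-dimethoxy-4-(methoxymethoxy)phenyl]-7-methoxy-2,3-dihydro-1-benzofuran-3-carboxylate (cis) | COCOc1c(OC)cc([C@@H]2Oc3c(OC)cc(C4OCCO4)cc3[C@@H]2C(=O)OC)cc1OC
F7 | step 6 | methyl (2R,3R)-5-(1,3-dioxolan-2-yl)-2-[3,5-dimethoxy-4-(methoxymethoxy)phenyl]-7-methoxy-2,3-dihydro-1-benzofuran-3-carboxylate (trans) | COCOc1c(OC)cc([C@@H]2Oc3c(OC)cc(C4OCCO4)cc3[C@H]2C(=O)OC)cc1OC
F8 | step 7 | (2R)-2-[5-(1,3-dioxolan-2-yl)-2-hydroxy-3-methoxyphenyl]-1-[3,5-dimethoxy-4-(methoxymethoxy)phenyl]pent-4-en-1-one | COCOc1c(OC)cc(C(=O)[C@H](CC=C)c2cc(C3OCCO3)cc(OC)c2O)cc1OC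
F9 | step 7 | (1RS,2R)-2-[5-(1,3-dioxolan-2-yl)-2-hydroxy-3-methoxyphenyl]-1-[3,5-dimethoxy-4-(methoxymethoxy)phenyl]pent-4-en-1-ol | COCOc1c(OC)cc(C(O)[C@H](CC=C)c2cc(C3OCCO3)cc(OC)c2O)cc1OC
F10 | step 8 | 2-[(2R,3R)-5-(1,3-dioxolan-2-yl)-2-[3,5-dimethoxy-4-(methoxymethoxy)phenyl]-7-methoxy-2,3-dihydro-1-benzofuran-3-yl]acetaldehyde | COCOc1c(OC)cc([C@@H]2Oc3c(OC)cc(C4OCCO4)cc3[C@H]2CC=O)cc1OC
F11 | step 8 | tert-butyl({2-[(2R,3R)-5-(1,3-dioxolan-2-yl)-2-[3,5-dimethoxy-4-(methoxymethoxy)phenyl]-7-methoxy-2,3-dihydro-1-benzofuran-3-yl]ethenyl}oxy)dimethylsilane (E/Z mixture) | COCOc1c(OC)cc([C@@H]2Oc3c(OC)cc(C4OCCO4)cc3[C@H]2C=CO[Si](C)(C)C(C)(C)C)cc1OC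
F12 | step 10 | (2R,3S)-2-[3,5-dimethoxy-4-(methoxymethoxy)phenyl]-3-(hydroxymethyl)-7-methoxy-2,3-dihydro-1-benzofuran-5-carbaldehyde | COCOc1c(OC)cc([C@@H]2Oc3c(OC)cc(C=O)cc3[C@H]2CO)cc1OC
A1 | alternative 1 | (2R)-6-bromo-2-[3,5-dimethoxy-4-(pivaloyloxy)phenyl]-8-methoxychroman-4-one | COc1cc([C@@H]2Oc3c(OC)cc(Br)cc3C(=O)C2)cc(OC)c1OC(=O)C(C)(C)C
A2 | alternative 1 | methyl (2R,3R)-5-bromo-2-[3,5-dimethoxy-4-(pivaloyloxy)phenyl]-7-methoxy-2,3-dihydro-1-benzofuran-3-carboxylate | COc1cc([C@@H]2Oc3c(OC)cc(Br)cc3[C@H]2C(=O)OC)cc(OC)c1OC(=O)C(C)(C)C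
A3 | alternative 2 | 4-bromo-2-[2-{[tert-butyl(dimethyl)silyl]oxy}-1-(4-methylbenzenesulfonyl)ethyl]-6-methoxyphenol (racemic) | COc1cc(Br)cc(C(CO[Si](C)(C)C(C)(C)C)S(=O)(=O)c2ccc(C)cc2)c1O
A4 | alternative 2 | 4-bromo-6-[2-{[tert-butyl(dimethyl)silyl]oxy}ethylidene]-2-methoxycyclohexa-2,4-dien-1-one | COC1=CC(Br)=CC(=CCO[Si](C)(C)C(C)(C)C)C1=O
A5 | alternative 2 | (2R,5R)-1-{[3,5-dimethoxy-4-(triisopropylsilyloxy)phenyl]methyl}-2,5-dimethylthiolan-1-ium trifluoromethanesulfonate | C[C@@H]1CC[C@@H](C)[S+]1Cc1cc(OC)c(O[Si](C(C)C)(C(C)C)C(C)C)c(OC)c1.[O-]S(=O)(=O)C(F)(F)F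
A6 | alternative 2 | (2R,3S)-5-bromo-3-({[tert-butyl(dimethyl)silyl]oxy}methyl)-2-[3,5-dimethoxy-4-(triisopropylsilyloxy)phenyl]-7-methoxy-2,3-dihydro-1-benzofuran | COc1cc([C@@H]2Oc3c(OC)cc(Br)cc3[C@H]2CO[Si](C)(C)C(C)(C)C)cc(OC)c1O[Si](C(C)C)(C(C)C)C(C)C
A7 | alternative 3 | tert-butyl(dimethyl){[(2E)-3-(4,4,5,5-tetramethyl-1,3,2-dioxaborolan-2-yl)prop-2-en-1-yl]oxy}silane | CC(C)(C)[Si](C)(C)OC/C=C/B1OC(C)(C)C(C)(C)O1
A8 | alternative 3 | [3,5-dimethoxy-4-(triisopropylsilyloxy)phenyl]lithium | COc1cc([Li])cc(OC)c1O[Si](C(C)C)(C(C)C)C(C)C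
A9 | alternative 3 | methyl 4-fluoro-3-methoxy-5-{[(trifluoromethyl)sulfonyl]oxy}benzoate | COC(=O)c1cc(OC)c(F)c(OS(=O)(=O)C(F)(F)F)c1
A10 | alternative 3 | methyl 3-[(1R,2S)-3-{[tert-butyl(dimethyl)silyl]oxy}-1-[3,5-dimethoxy-4-(triisopropylsilyloxy)phenyl]-1-(4,4,5,5-tetramethyl-1,3,2-dioxaborolan-2-yl)propan-2-yl]-4-fluoro-5-methoxybenzoate | COc1cc([C@H](B2OC(C)(C)C(C)(C)O2)[C@H](CO[Si](C)(C)C(C)(C)C)c2cc(C(=O)OC)cc(OC)c2F)cc(OC)c1O[Si](C(C)C)(C(C)C)C(C)C
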